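The earlier runs and the new flask were computed with made-up constants.

Ring is what is wanted here, counted as a fraction of the substrate charged, and the zero of the scale is a flask where closure takes no time: whatever substrate has lost, ring has gained.

| setting | eta | Saturday's | Tuesday's |
|---|---|---|---|
| substrate | 1 M (in portions, 3) | 1.0 M | 1.0 M (in portions, 3) |
| activator | 1.7 equiv | 3.00 equiv | 1.50 equiv |
| remark | run made earlier; portions every 3.0 h | everything together at the start | the portions of substrate follow each other after 3.0 h, the first at the start |
| time |  | 3.0 h | 10 h |

eta run (percent of the substrate charged)

| time / h | ring / % | substrate / % |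
|---|---|---|
| 1.50 | 7.5 | 13.0 |
| 3.00 | 17.3 | 3.6 |
| 5.00 | 34.8 | 13.4 |
| 6.00 | 42.5 | 6.4 |
| 8.00 | 60.0 | 17.0 |
| 10.0 | 73.1 | 8.5 |

(each reading ± 0.5 percentage points)

- the winner by amount of ring, in percent of the substrate charged; "neither" if no more than 2 percentage points parts them (Saturday's / Tuesday's / neither)
- how much ring is there at the end, in percent of the substrate charged: Saturday's
- how much ring is there at the end, in percent of the substrate charged: Tuesday's



The eta run leaves that zero at once. At 3.00 h its first portion, a third of the charge, is down to 3.6% as substrate, yet ring stands at 17.3%, about half of that portion. Substrate has fallen further than ring has risen, so something must wait between them. This gap, portion minus ring minus substrate, reads 12.8% at 1.50 h and 12.4% at 3.00 h.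

Ring grows meanwhile, and its rate over the mean gap reads 0.517 h⁻¹, which gives a closure half-time 1.34 h.

Substrate in the eta run falls at 0.628 h⁻¹. Taken in proportion to activator, that becomes 1.11 h⁻¹ for Saturday's flask, whose activation half-life is shorter than the closure half-time. The two rates part by a factor of only 2.15, so neither link is dropped from the reckoning, and two first-order links in series, the activation taken as pseudo-first-order, give 63.4% of ring at 3.0 h. Tuesday's flask has the eta timing with somewhat less activator, so it should land a little under 73.1%, which is still above that figure.

The forecast, lower on Saturday's, gives 55% for Saturday's and 68% for Tuesday's, and says “Tuesday's likely wins”.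

The flasks give 60.7% for Saturday's and 69.8% for Tuesday's, so the winner is Tuesday's.

    substrate + activated form → open dimer (k = 0.0616 M⁻¹ h⁻¹)
    activated form ⇌ ring (K = 12.1, k = 0.561 h⁻¹)
    substrate + activator → activated form (k = 0.431 M⁻¹ h⁻¹)
    ring → over-reaction product (k = 6.54 × 10⁻⁴ h⁻¹)

Saturday's flask is stopped after 2.24 closure half-times, with 30.9% still standing as activated form. The time given is the main reason for its shortfall: Saturday's flask holds 60.7% of ring at 3.0 h and 87.4% when left to 30.0 h.

For Tuesday's flask read at 25 h, the extra time is 11.2 half-times, so the 26.2% waiting as substrate and activated form should lift ring to 96.0%. The computed flask holds 86.9%, with 7.37% still activated form, so a one-way half-time overstates it.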